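The numbers are invented; the flask was simulated.

Friday's flask holds 500 free monomer per initiator and Sunday's 148, but a chain's length depends on how much of that initiator begins chains and how much free monomer has reacted by the end.

- Friday's: free monomer 0.27 M; initiator 0.54 mM; time 12 h
- Sunday's: free monomer 0.080 M; initiator 0.54 mM; time 12 h

1. which of the two ends with the longer chains by the average number of monomer units in a chain (chains begun, living or dead) ("neither" if they lie within 10%) (Friday's / Sunday's / neither)
2. average number of monomer units in a chain (chains begun, living or dead) at the end, Friday's
3. average number of monomer units in a chain (chains begun, living or dead) at the end, Sunday's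

- the average divides the monomer in chains by the number of chains begun, living and dead together
- run time (Friday's): 12 h

Initiator and free monomer begin a living end, a living end adds free monomer, and initiator also decays to spent initiator. Two numbers seem not to go together, with initiator the reagent charged in the smaller amount: its half-life by decay alone is 7.5 h, while free monomer's half-life by initiation alone on Friday's, the other concentrations held at their charge, is far longer, 33 d, as if initiator must decay before it begins anything. But that long time is the monomer's clock. In the initiator's balance, initiation is pseudo-first-order, with its constant times the charged [free monomer] at 0.432 h⁻¹ on Friday's and 0.128 h⁻¹ on Sunday's, both faster than decay at 0.093 h⁻¹. So I carry the start share, initiation's rate over the sum of initiation and decay at the charged [free monomer], the part of initiator consumed at the start that begins chains: 82.3% on Friday's and 57.9% on Sunday's.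

Holding [free monomer] at its charge, I get 4.44 × 10⁻⁴ M chains begun on Friday's and 2.91 × 10⁻⁴ M on Sunday's. Integrating the rise of the living ends through propagation, I reckon that 55.4% of the free monomer reacts on Friday's and 35.5% on Sunday's, so my lengths are 337 on Friday's and 97.7 on Sunday's.

The forecast says Friday's, with 340 and 100, noting that “initiation must compete with the initiator's first-order loss”. The flask gives Friday's, with 340 on Friday's and 101 on Sunday's.

    free monomer + initiator → living end + monomer in chains (k1 = 1.6 M⁻¹ h⁻¹)
    free monomer + living end → monomer in chains + living end, rate k2*[living end]*[free monomer] (k2 = 180 M⁻¹ h⁻¹)
    initiator → spent initiator (k3 = 0.093 h⁻¹)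

On Friday's, initiation and decay ran while initiator stood, 5.85% of its charge at 6.00 h, and at 12.0 h the flask holds 4.34 × 10⁻⁴ M living ends and 1.02 × 10⁻⁴ M spent initiator. Propagation went on with 4.14 × 10⁻⁴ M living ends at 6.00 h, leaving 45.3% of the free monomer at 12.0 h. A neighbour of Friday's with 3.2 × 10⁻⁴ M initiator keeps that start share, which contains no initiator charge, so I expect 2.63 × 10⁻⁴ M chains and a length of 391. The computed length is 392.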